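**Plan**

- Numbering used throughout: seven-membered ring C1(=CH2)–C2(OH)–C3H2–C4–C5(OH)–C6–C10; cyclopentene C6–C7(CH3)=C8–C9–C10; side chain C11(CH3)–C12(OAc)–C13=C14–C15(CH3)2OH.
- Enabling feature: C3 is the only CH2 of the seven-membered ring and lies between the oxygenated C2 and the branch carbon C4, so that ring can be closed last by a C2 acyl radical adding to C3 of a C4=C3H2 alkene (cut C2–C3).
- Further cuts, in retrosynthetic order: C7–CH3 (enol triflate coupling), C5–C6 (aldol), C1–C10 (Mukaiyama–Michael on cyclopent-2-enone), C4=C3 (methylenation), C11–C12 (crotylboration).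
- Forward: the side-chain aldehyde (C3–C5, C11–C15) is built from 2-methylbut-3-yn-2-ol; it and a C1–C2 ketene acetal are joined to the bought five-membered ring by Michael addition then aldol; the seven-membered ring closes in step 17; then C1=CH2, C2–OH and deprotection.
- Stereochemistry: C11/C12 from (E)-crotyldiisopinocampheylborane; C10 from a chiral oxazaborolidinium catalyst; C6 (trans to C10) and C5 (anti aldol) by relay from C10; C4 by hydrogen-atom transfer anti to C5–OSi; C2 by CBS reduction; C1 is transient.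

Key step: step 17

Assumption: the Mukaiyama–Michael addition is taken to give C1 mainly as drawn (1S); either C1 epimer would serve, because C1 becomes trigonal in step 19.

**Route**

Step 1
Reactants: 1 2-methylbut-3-yn-2-ol
Product: 2 triethyl[(2-methylbut-3-yn-2-yl)oxy]silane
Conditions: TESCl, imidazole, DMAP (cat.), DMF, 0 °C to rt
Reagents that add atoms: chlorotriethylsilane, CC[Si](Cl)(CC)CC
Why: Imidazole/DMAP-mediated silyl transfer masks the tertiary C15 hydroxyl for the organometallic steps that follow; no stereocentre is involved.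

Step 2
Reactants: 2 triethyl[(2-methylbut-3-yn-2-yl)oxy]silane
Product: 4 4-methyl-4-(triethylsilyloxy)pent-2-ynal, via lithium acetylide 3 (not isolated)
Conditions: n-BuLi, THF, −78 °C; DMF, −78 to 0 °C; inverse quench into aq. KH2PO4
Reagents that add atoms: N,N-dimethylformamide, CN(C)C=O
Why: Formylation of a lithium acetylide with DMF adds C12 as the aldehyde carbon, and the buffered inverse quench releases the ynal without amine-induced decomposition.

Step 3
Reactants: 4 4-methyl-4-(triethylsilyloxy)pent-2-ynal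
Product: 6 (3R,4R)-3,7-dimethyl-7-(triethylsilyloxy)oct-1-en-5-yn-4-ol, via diisopinocampheylborinate 5 (not isolated)
Conditions: trans-but-2-ene, KOt-Bu, n-BuLi, THF, −78 to −45 °C; (+)-Ipc2BOMe [from (−)-α-pinene], −78 °C; BF3·OEt2; 4, −78 °C; then NaOH, H2O2, 0 °C to rt
Reagents that add atoms: trans-but-2-ene, C/C=C/C
Why: Brown crotylboration through a closed chair transition state makes the (E)-crotyl reagent give the anti C11-methyl/C12-hydroxyl pair, and the isopinocampheyl groups from (−)-α-pinene should direct the crotyl unit to the Re face of the ynal, setting (11R) and the C12 configuration of the target.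

Step 4
Reactants: 6 (3R,4R)-3,7-dimethyl-7-(triethylsilyloxy)oct-1-en-5-yn-4-ol
Product: 7 (3R,4S,5E)-3,7-dimethyl-7-(triethylsilyloxy)octa-1,5-dien-4-ol
Conditions: NaAlH2(OCH2CH2OMe)2, THF, 0 °C; aq. potassium sodium tartrate
Reagents that add atoms: none
Why: Hydroxyl-directed trans-hydroalumination of the propargylic alcohol followed by protonolysis should give only the (13E)-alkene, the temperature being held at 0 °C so that the vinylalanate does not expel the C15 silyloxy group to an allene.

Step 5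
Reactants: 7 (3R,4S,5E)-3,7-dimethyl-7-(triethylsilyloxy)octa-1,5-dien-4-ol
Product: 8 (3R,4S,5E)-3,7-dimethyl-4,7-bis(triethylsilyloxy)octa-1,5-diene
Conditions: TESCl, imidazole, DMF, 0 °C to rt
Reagents that add atoms: chlorotriethylsilane, CC[Si](Cl)(CC)CC
Why: Standard silylation of the secondary allylic alcohol; TES is chosen for C12–O so that it can later be cleaved together with the primary TES ether while the C5 TBS ether stays.

Step 6
Reactants: 8 (3R,4S,5E)-3,7-dimethyl-4,7-bis(triethylsilyloxy)octa-1,5-diene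
Product: 10 (3R,4R,5E)-3,7-dimethyl-4,7-bis(triethylsilyloxy)oct-5-en-1-ol, via alkylborane 9 (not isolated)
Conditions: 9-BBN, THF, 0 °C to rt; then NaOH, H2O2, 0 °C
Reagents that add atoms: hydrogen peroxide, OO
Why: Anti-Markovnikov hydroboration–oxidation; 9-BBN reacts with the monosubstituted vinyl group far faster than with the hindered 1,2-disubstituted C13=C14 alkene, giving the C5 primary alcohol.

Step 7
Reactants: 10 (3R,4R,5E)-3,7-dimethyl-4,7-bis(triethylsilyloxy)oct-5-en-1-ol
Product: 11 (3R,4R,5E)-3,7-dimethyl-4,7-bis(triethylsilyloxy)oct-5-enal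
Conditions: Dess–Martin periodinane, NaHCO3, CH2Cl2, 0 °C to rt
Reagents that add atoms: none
Why: Buffered Dess–Martin oxidation takes the primary alcohol to the aldehyde without touching the silyl ethers or the β-stereocentre C11.

Step 8
Reactants: 11 (3R,4R,5E)-3,7-dimethyl-4,7-bis(triethylsilyloxy)oct-5-enal
Product: 12 (3R,4S,5E)-3,7-dimethyl-2-methylidene-4,7-bis(triethylsilyloxy)oct-5-enal
Conditions: 37% aq. CH2O, pyrrolidine (10 mol %), propionic acid (10 mol %), i-PrOH, 45 °C
Reagents that add atoms: formaldehyde, C=O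
Why: Organocatalytic α-methylenation (Mannich condensation of the enamine with formaldehyde, then amine elimination) installs C3 on C4; C11 is β to the carbonyl and is not enolised.

Step 9
Reactants: 13 methyl 3-hydroxypropanoate
Product: 14 methyl 3-(triethylsilyloxy)propanoate
Conditions: TESCl, imidazole, CH2Cl2, 0 °C
Reagents that add atoms: chlorotriethylsilane, CC[Si](Cl)(CC)CC
Why: Routine silylation of the primary alcohol that will become the C1 hydroxymethyl group.

Step 10
Reactants: 14 methyl 3-(triethylsilyloxy)propanoate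
Product: 15 (E)-1-methoxy-3-(triethylsilyloxy)-1-(trimethylsilyloxy)prop-1-ene (mainly E)
Conditions: LiN(i-Pr)2, TMSCl (present from the start), THF, −78 °C; warm to rt, filter under argon
Reagents that add atoms: chlorotrimethylsilane, C[Si](C)(C)Cl
Why: Kinetic ester enolisation with internal silyl chloride quench traps the β-silyloxy enolate as the O-silyl ketene acetal before it can eliminate triethylsilanolate.

Step 11
Reactants: 15 (E)-1-methoxy-3-(triethylsilyloxy)-1-(trimethylsilyloxy)prop-1-ene; 16 cyclopent-2-en-1-one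
Product: 17 methyl (2S)-3-(triethylsilyloxy)-2-[(1R)-3-(trimethylsilyloxy)cyclopent-2-en-1-yl]propanoate
Conditions: (R)-3,3-diphenyl-1-(o-tolyl)tetrahydro-1H,3H-pyrrolo[1,2-c][1,3,2]oxazaborole·HNTf2 (10 mol %; the antipode is equally available should the sense of induction require it), Ph3PO (25 mol %), toluene, −40 °C; non-aqueous work-up
Reagents that add atoms: none
Why: Enantioselective Mukaiyama–Michael addition in which the cationic oxazaborolidinium binds the enone carbonyl and shields one face of C10, the ketene acetal adds to the open face and the silyl group is passed to the enolate oxygen (Ph3PO intercepting free silyl cation), giving the regiodefined C6=C7 silyl enol ether with (10R) configuration.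

Step 12
Reactants: 17 methyl (2S)-3-(triethylsilyloxy)-2-[(1R)-3-(trimethylsilyloxy)cyclopent-2-en-1-yl]propanoate; 12 (3R,4S,5E)-3,7-dimethyl-2-methylidene-4,7-bis(triethylsilyloxy)oct-5-enal
Product: 20 methyl (2S)-2-{(1R,2R)-2-[(1S,3R,4S,5E)-1-hydroxy-3,7-dimethyl-2-methylidene-4,7-bis(triethylsilyloxy)oct-5-en-1-yl]-3-oxocyclopentyl}-3-(triethylsilyloxy)propanoate, via potassium enolate 18 (not isolated), via chlorozinc enolate 19 (not isolated)
Conditions: KOt-Bu, THF, −78 °C; ZnCl2 (in Et2O), −78 °C; 12, −78 to −40 °C; aq. NH4Cl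
Reagents that add atoms: none
Why: Alkoxide cleavage of the silyl enol ether gives the regiodefined enolate without touching the methyl ester, and the zinc enolate should add to the aldehyde through a closed six-membered chair transition state on the ring face anti to the C10 substituent (C6/C10 trans) with the anti relationship at C5 that an E(O)-enolate gives, any (10S) material from step 11 being removed here as a diastereomer.

Step 13
Reactants: 20 aldol adduct (C5–OH, C7 ketone)
Product: 21 methyl (2S)-2-{(1R,2R)-2-[(1S,3R,4S,5E)-1-(tert-butyldimethylsilyloxy)-3,7-dimethyl-2-methylidene-4,7-bis(triethylsilyloxy)oct-5-en-1-yl]-3-oxocyclopentyl}-3-(triethylsilyloxy)propanoate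
Conditions: TBSOTf, 2,6-lutidine, CH2Cl2, −78 °C
Reagents that add atoms: tert-butyldimethylsilyl trifluoromethanesulfonate, CC(C)(C)[Si](C)(C)OS(=O)(=O)C(F)(F)F
Why: Silylation with the silyl triflate at −78 °C should be faster than retro-aldol or enol silylation and gives the robust C5 TBS ether that outlasts the TES groups.

Step 14
Reactants: 21 C5-TBS-protected keto ester
Product: 23 methyl (2S)-2-{(1R,5R)-5-[(1S,3R,4S,5E)-1-(tert-butyldimethylsilyloxy)-3,7-dimethyl-2-methylidene-4,7-bis(triethylsilyloxy)oct-5-en-1-yl]-4-(trifluoromethylsulfonyloxy)cyclopent-3-en-1-yl}-3-(triethylsilyloxy)propanoate, via lithium enolate 22 (not isolated)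
Conditions: LiN(i-Pr)2 (1.05 equiv), THF, −78 °C; N-(5-chloropyridin-2-yl)bis(trifluoromethanesulfonimide), −78 to −20 °C
Reagents that add atoms: N-(5-chloropyridin-2-yl)-1,1,1-trifluoro-N-(trifluoromethylsulfonyl)methanesulfonamide, O=S(=O)(N(c1ccc(Cl)cn1)S(=O)(=O)C(F)(F)F)C(F)(F)F
Why: Kinetic deprotonation by the hindered amide at the open C8 methylene (not at C6, where loss of the C5 silyloxy group would follow, nor at the less acidic ester α-carbon C1) and O-triflation of the enolate give the C7=C8 enol triflate.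

Step 15
Reactants: 23 C7 enol triflate
Product: 24 methyl (2S)-2-{(1R,5S)-5-[(1S,3R,4S,5E)-1-(tert-butyldimethylsilyloxy)-3,7-dimethyl-2-methylidene-4,7-bis(triethylsilyloxy)oct-5-en-1-yl]-4-methylcyclopent-3-en-1-yl}-3-(triethylsilyloxy)propanoate
Conditions: MeZnCl, Pd(PPh3)4 (5 mol %), THF, 50 °C
Reagents that add atoms: methylzinc chloride, C[Zn]Cl
Why: Negishi coupling (oxidative addition of zerovalent palladium into the enol triflate, transmetalation from zinc, reductive elimination) installs the C7 methyl group with the C7=C8 position retained, ester and silyl ethers being inert to the organozinc.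

Step 16
Reactants: 24 C7-methyl cyclopentene methyl ester
Product: 25 Se-phenyl (2S)-2-{(1R,5S)-5-[(1S,3R,4S,5E)-1-(tert-butyldimethylsilyloxy)-3,7-dimethyl-2-methylidene-4,7-bis(triethylsilyloxy)oct-5-en-1-yl]-4-methylcyclopent-3-en-1-yl}-3-(triethylsilyloxy)propaneselenoate
Conditions: Me2AlSePh (from AlMe3 and PhSeH, toluene, 0 °C), CH2Cl2, 0 °C to rt
Reagents that add atoms: dimethylaluminium benzeneselenolate, C[Al](C)[Se]c1ccccc1
Why: Ester-to-selenoester exchange in which aluminium activates the ester carbonyl and delivers the selenolate, driven by Al–O bond formation, under non-basic conditions that leave C1 and its β-silyloxy group alone.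

Step 17
Reactants: 25 Se-phenyl selenoester with C4=C3H2, C5–OTBS, C1–CH2OTES and the full side chain
Product: 26 (1S,4S,5R,6S,10R)-5-(tert-butyldimethylsilyloxy)-7-methyl-1-[(triethylsilyloxy)methyl]-4-[(2R,3S,4E)-6-methyl-3,6-bis(triethylsilyloxy)hept-4-en-2-yl]bicyclo[5.3.0]dec-7-en-2-one (target numbering; trans ring fusion)
Conditions: (Me3Si)3SiH (1.5 equiv), AIBN (0.2 equiv), benzene (0.005 M), 80 °C, slow addition of silane and initiator
Reagents that add atoms: none
Why: The silyl radical from (Me3Si)3SiH and AIBN abstracts the phenylseleno group, and the nucleophilic C2 acyl radical adds to the unsubstituted terminus C3 of the C4=C3H2 alkene, forming the C2–C3 bond and the seven-membered ring by 7-endo-trig closure, after which the tertiary C4 radical takes hydrogen from the silane. The closest known reaction type is the reductive cyclisation of acyl radicals from Se-phenyl selenoesters onto alkenes that carry an internal substituent, for which endo closure to seven-membered ketones is the established mode. The new C4 stereocentre (4S) is set in the hydrogen transfer, the bulky silane being expected to approach the ring radical anti to the adjacent C5 tert-butyldimethylsilyloxy group, which places the side chain cis to C5–O; C1, C5, C6 and C10 are untouched and the ring fusion stays trans. The step needs endo over 6-exo regioselectivity, secured by full substitution at C4 (exo attack would create a quaternary centre and a primary radical), and preference over 5-exo attack on C8 of the cyclopentene, which would require both ring substituents pseudoaxial and would build a strained bicyclo[2.2.1]heptan-2-one. Premature reduction to the aldehyde and decarbonylation are held back by high dilution, slow addition of the comparatively slow hydrogen donor and the unstabilised secondary nature of the C1 radical that loss of CO would give.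

Step 18
Reactants: 26 cyclised C2 ketone
Product: 27 (1S,4S,5R,6S,10R)-5-(tert-butyldimethylsilyloxy)-1-(hydroxymethyl)-4-[(2R,3S,4E)-3-hydroxy-6-methyl-6-(triethylsilyloxy)hept-4-en-2-yl]-7-methylbicyclo[5.3.0]dec-7-en-2-one
Conditions: HF·pyridine, pyridine, THF, 0 °C
Reagents that add atoms: none
Why: Buffered HF·pyridine should cleave the primary and the secondary allylic TES ethers much faster than the hindered secondary TBS ether and the tertiary TES ether, exposing exactly the two hydroxyls to be acetylated (loss of some tertiary TES would be harmless, since a tertiary alcohol is not acetylated in step 19 and that group is removed in step 21 anyway).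

Step 19
Reactants: 27 C1-hydroxymethyl C12-hydroxy ketone
Product: 29 (4S,5R,6S,10R)-4-[(2R,3S,4E)-3-acetoxy-6-methyl-6-(triethylsilyloxy)hept-4-en-2-yl]-5-(tert-butyldimethylsilyloxy)-7-methyl-1-methylidenebicyclo[5.3.0]dec-7-en-2-one, via diacetate 28 (not isolated)
Conditions: Ac2O, pyridine, DMAP (cat.), CH2Cl2, 0 °C to rt; then DBU, 0 °C
Reagents that add atoms: acetic anhydride, CC(=O)OC(C)=O
Why: Acetylation installs the C12 acetate of the target and turns the C1 hydroxymethyl group into a β-acetoxy ketone, from which DBU removes acetic acid by E1cB elimination to the exocyclic enone (erasing C1), while the C12 allylic acetate has no acidifying carbonyl and stays.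

Step 20
Reactants: 29 exocyclic enone
Product: 30 (2R,4S,5R,6S,10R)-4-[(2R,3S,4E)-3-acetoxy-6-methyl-6-(triethylsilyloxy)hept-4-en-2-yl]-5-(tert-butyldimethylsilyloxy)-7-methyl-1-methylidenebicyclo[5.3.0]dec-7-en-2-ol
Conditions: (S)-1-methyl-3,3-diphenyltetrahydro-1H,3H-pyrrolo[1,2-c][1,3,2]oxazaborole [(S)-Me-CBS, 1.0 equiv], catecholborane, toluene, −78 °C
Reagents that add atoms: none
Why: Corey–Bakshi–Shibata reduction, in which the oxazaborolidine binds the ketone with the 1-methylidene carbon as the large flank and delivers hydride within the complex to the β face of C2, should give the (2R) alcohol by reagent control as a 1,2-reduction only, the low temperature suppressing conjugate reduction of the s-cis enone.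

Step 21
Reactants: 30 C5-TBS C15-TES allylic alcohol
Product: 31 CNP0213969.2, (2R,4S,5R,6S,10R)-4-[(2R,3S,4E)-3-acetoxy-6-hydroxy-6-methylhept-4-en-2-yl]-7-methyl-1-methylidenebicyclo[5.3.0]dec-7-ene-2,5-diol (target numbering)
Conditions: HF·pyridine (excess), THF, 0 °C to rt
Reagents that add atoms: none
Why: Fluoride-driven desilylation (Si–F bond formation) removes the C5 TBS and C15 TES ethers under buffered, weakly acidic conditions that should neither migrate the C12 acetate nor ionise the allylic alcohols.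

**Compound list**

1 | 2-methylbut-3-yn-2-ol | CC(C)(O)C#C | starting material
2 | triethyl[(2-methylbut-3-yn-2-yl)oxy]silane | CC(C)(C#C)O[Si](CC)(CC)CC | intermediate
3 | [3-methyl-3-(triethylsilyloxy)but-1-yn-1-yl]lithium | [Li]C#CC(C)(C)O[Si](CC)(CC)CC | intermediate (not isolated)
4 | 4-methyl-4-(triethylsilyloxy)pent-2-ynal | O=CC#CC(C)(C)O[Si](CC)(CC)CC | intermediate
5 | O-diisopinocampheylboryl derivative of 6 | C=C[C@@H](C)[C@H](C#CC(C)(C)O[Si](CC)(CC)CC)OB([C@H]1C[C@H]2C[C@@H]([C@@H]1C)C2(C)C)[C@H]1C[C@H]2C[C@@H]([C@@H]1C)C2(C)C | intermediate (not isolated)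
6 | (3R,4R)-3,7-dimethyl-7-(triethylsilyloxy)oct-1-en-5-yn-4-ol | C=C[C@@H](C)[C@H](C#CC(C)(C)O[Si](CC)(CC)CC)O | intermediate
7 | (3R,4S,5E)-3,7-dimethyl-7-(triethylsilyloxy)octa-1,5-dien-4-ol | C=C[C@@H](C)[C@H](/C=C/C(C)(C)O[Si](CC)(CC)CC)O | intermediate
8 | (3R,4S,5E)-3,7-dimethyl-4,7-bis(triethylsilyloxy)octa-1,5-diene | C=C[C@@H](C)[C@H](/C=C/C(C)(C)O[Si](CC)(CC)CC)O[Si](CC)(CC)CC | intermediate
9 | 9-[(3R,4R,5E)-3,7-dimethyl-4,7-bis(triethylsilyloxy)oct-5-en-1-yl]-9-borabicyclo[3.3.1]nonane | C(CB1C2CCCC1CCC2)[C@@H](C)[C@H](/C=C/C(C)(C)O[Si](CC)(CC)CC)O[Si](CC)(CC)CC | intermediate (not isolated)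
10 | (3R,4R,5E)-3,7-dimethyl-4,7-bis(triethylsilyloxy)oct-5-en-1-ol | OCC[C@@H](C)[C@H](/C=C/C(C)(C)O[Si](CC)(CC)CC)O[Si](CC)(CC)CC | intermediate
11 | (3R,4R,5E)-3,7-dimethyl-4,7-bis(triethylsilyloxy)oct-5-enal | O=CC[C@@H](C)[C@H](/C=C/C(C)(C)O[Si](CC)(CC)CC)O[Si](CC)(CC)CC | intermediate
12 | (3R,4S,5E)-3,7-dimethyl-2-methylidene-4,7-bis(triethylsilyloxy)oct-5-enal | O=CC(=C)[C@@H](C)[C@H](/C=C/C(C)(C)O[Si](CC)(CC)CC)O[Si](CC)(CC)CC | intermediate
13 | methyl 3-hydroxypropanoate | COC(=O)CCO | starting material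
14 | methyl 3-(triethylsilyloxy)propanoate | COC(=O)CCO[Si](CC)(CC)CC | intermediate
15 | (E)-1-methoxy-3-(triethylsilyloxy)-1-(trimethylsilyloxy)prop-1-ene | CO/C(=C\CO[Si](CC)(CC)CC)O[Si](C)(C)C | intermediate
16 | cyclopent-2-en-1-one | O=C1C=CCC1 | starting material
17 | methyl (2S)-3-(triethylsilyloxy)-2-[(1R)-3-(trimethylsilyloxy)cyclopent-2-en-1-yl]propanoate | COC(=O)[C@H](CO[Si](CC)(CC)CC)[C@@H]1CCC(O[Si](C)(C)C)=C1 | intermediate
18 | potassium enolate from 17 (C6=C7, O–K) | COC(=O)[C@H](CO[Si](CC)(CC)CC)[C@@H]1CCC([O-])=C1.[K+] | intermediate (not isolated)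
19 | chlorozinc enolate from 18 | COC(=O)[C@H](CO[Si](CC)(CC)CC)[C@@H]1CCC(O[Zn]Cl)=C1 | intermediate (not isolated)
20 | aldol adduct (1S,5S,6R,10R,11R,12S; C5–OH, C7 ketone; systematic name in step 12) | COC(=O)[C@H](CO[Si](CC)(CC)CC)[C@@H]1CCC(=O)[C@H]1[C@H](O)C(=C)[C@@H](C)[C@H](/C=C/C(C)(C)O[Si](CC)(CC)CC)O[Si](CC)(CC)CC | intermediate
21 | C5 TBS ether of 20 | COC(=O)[C@H](CO[Si](CC)(CC)CC)[C@@H]1CCC(=O)[C@H]1[C@H](O[Si](C)(C)C(C)(C)C)C(=C)[C@@H](C)[C@H](/C=C/C(C)(C)O[Si](CC)(CC)CC)O[Si](CC)(CC)CC | intermediate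
22 | lithium C7=C8 enolate of 21 | COC(=O)[C@H](CO[Si](CC)(CC)CC)[C@@H]1CC=C([O-])[C@H]1[C@H](O[Si](C)(C)C(C)(C)C)C(=C)[C@@H](C)[C@H](/C=C/C(C)(C)O[Si](CC)(CC)CC)O[Si](CC)(CC)CC.[Li+] | intermediate (not isolated)
23 | C7=C8 enol triflate (1S,5S,6R,10R,11R,12S) | COC(=O)[C@H](CO[Si](CC)(CC)CC)[C@@H]1CC=C(OS(=O)(=O)C(F)(F)F)[C@H]1[C@H](O[Si](C)(C)C(C)(C)C)C(=C)[C@@H](C)[C@H](/C=C/C(C)(C)O[Si](CC)(CC)CC)O[Si](CC)(CC)CC | intermediate
24 | C7-methyl cyclopentene methyl ester (1S,5S,6S,10R,11R,12S) | COC(=O)[C@H](CO[Si](CC)(CC)CC)[C@@H]1CC=C(C)[C@H]1[C@H](O[Si](C)(C)C(C)(C)C)C(=C)[C@@H](C)[C@H](/C=C/C(C)(C)O[Si](CC)(CC)CC)O[Si](CC)(CC)CC | intermediate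
25 | Se-phenyl selenoester (1S,5S,6S,10R,11R,12S), precursor of the key step | O=C([Se]c1ccccc1)[C@H](CO[Si](CC)(CC)CC)[C@@H]1CC=C(C)[C@H]1[C@H](O[Si](C)(C)C(C)(C)C)C(=C)[C@@H](C)[C@H](/C=C/C(C)(C)O[Si](CC)(CC)CC)O[Si](CC)(CC)CC | intermediate
26 | trans-fused bicyclo[5.3.0]dec-7-en-2-one (1S,4S,5R,6S,10R,11R,12S) with 1-CH2OTES, 5-OTBS, 12-OTES, 15-OTES | O=C1C[C@@H]([C@@H](C)[C@H](/C=C/C(C)(C)O[Si](CC)(CC)CC)O[Si](CC)(CC)CC)[C@@H](O[Si](C)(C)C(C)(C)C)[C@@H]2C(C)=CC[C@H]2[C@H]1CO[Si](CC)(CC)CC | intermediate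
27 | 1-hydroxymethyl 12-hydroxy ketone (5-OTBS, 15-OTES) | O=C1C[C@@H]([C@@H](C)[C@H](/C=C/C(C)(C)O[Si](CC)(CC)CC)O)[C@@H](O[Si](C)(C)C(C)(C)C)[C@@H]2C(C)=CC[C@H]2[C@H]1CO | intermediate
28 | diacetate of 27 (1-CH2OAc, 12-OAc) | O=C1C[C@@H]([C@@H](C)[C@H](/C=C/C(C)(C)O[Si](CC)(CC)CC)OC(C)=O)[C@@H](O[Si](C)(C)C(C)(C)C)[C@@H]2C(C)=CC[C@H]2[C@H]1COC(C)=O | intermediate (not isolated)
29 | 1-methylidene-2-ketone (4S,5R,6S,10R,11R,12S) with 12-OAc, 5-OTBS, 15-OTES | C=C1C(=O)C[C@@H]([C@@H](C)[C@H](/C=C/C(C)(C)O[Si](CC)(CC)CC)OC(C)=O)[C@@H](O[Si](C)(C)C(C)(C)C)[C@@H]2C(C)=CC[C@@H]12 | intermediate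
30 | (2R)-allylic alcohol with 12-OAc, 5-OTBS, 15-OTES | C=C1[C@H](O)C[C@@H]([C@@H](C)[C@H](/C=C/C(C)(C)O[Si](CC)(CC)CC)OC(C)=O)[C@@H](O[Si](C)(C)C(C)(C)C)[C@@H]2C(C)=CC[C@@H]12 | intermediate
31 | CNP0213969.2 | C=C1[C@H](O)C[C@@H]([C@@H](C)[C@H](/C=C/C(C)(C)O)OC(C)=O)[C@@H](O)[C@@H]2C(C)=CC[C@@H]12 | target

**Step count and risks**

Total steps: 21. Longest linear sequence: 18 (steps 1–8, then 12–21).

Most likely to fail:

1. Step 17. The acyl radical may close 5-exo onto C8 of the cyclopentene, or be reduced or lose CO before it cyclises, and hydrogen transfer to the C4 radical may occur from the face syn to the C5 silyloxy group. Fallback (sets out from 24, returns at 26): the same C2–C3 bond is closed by polar chemistry with C4 set beforehand. 9-BBN in THF adds to the 1,1-disubstituted C4=C3 alkene of 24, the fastest-reacting alkene, with hydrogen delivered to C4 anti to the C5 silyloxy group under acyclic 1,2-control, giving the alkylborane F1. NaOH/H2O2 converts it into the C3 primary alcohol F2, and I2, PPh3 and imidazole give the primary iodide F3. i-Bu2AlH in CH2Cl2 at −78 °C reduces the methyl ester to the iodo aldehyde F4. SmI2 with HMPA in THF closes the ring in a Barbier cyclisation to the cycloheptanol F5 (C2 epimers), and Dess–Martin periodinane oxidises F5 to ketone 26.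

2. Step 20. The facial bias of the substrate (side chain, silyloxy group and C9 all on the β face) may override the catalyst, so that hydride enters from the α face. Fallback (sets out from 29, returns at 30): the substrate-controlled epimer is made on purpose and inverted. Luche reduction of 29 (NaBH4, CeCl3·7H2O, MeOH, −78 °C) gives the (2S)-allylic alcohol F6. Mitsunobu reaction with chloroacetic acid (PPh3, DIAD, THF, 0 °C) inverts C2 to the (2R)-chloroacetate F7. Thiourea and NaHCO3 in EtOH remove the chloroacetyl group in the presence of the C12 acetate to give 30.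

3. Step 11. Enantioface discrimination of the Lewis-acid-bound cyclopentenone by the β-silyloxy ketene acetal may be weak. Fallback (sets out from 15 and 16, returns at 20): catalyst control is replaced by separation of diastereomers after union with the enantiopure aldehyde. An achiral acid (HNTf2, 1 mol %, CH2Cl2, −78 °C) gives the racemic silyl enol ether F8. Under the conditions of step 12 this passes through the racemic potassium enolate F9 and the racemic chlorozinc enolate F10 and is joined to 12. The (10R) half gives 20, the (10S) half gives the diastereomeric aldol F11, and chromatography removes F11.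

**Further compounds**

F1 | step 17 | B-alkyl-9-borabicyclo[3.3.1]nonane from 24 (boron on C3, 4S) | COC(=O)[C@H](CO[Si](CC)(CC)CC)[C@@H]1CC=C(C)[C@H]1[C@H](O[Si](C)(C)C(C)(C)C)[C@@H](CB1C2CCCC1CCC2)[C@@H](C)[C@H](/C=C/C(C)(C)O[Si](CC)(CC)CC)O[Si](CC)(CC)CC
F2 | step 17 | C3 primary alcohol (C4–H set) | COC(=O)[C@H](CO[Si](CC)(CC)CC)[C@@H]1CC=C(C)[C@H]1[C@H](O[Si](C)(C)C(C)(C)C)[C@@H](CO)[C@@H](C)[C@H](/C=C/C(C)(C)O[Si](CC)(CC)CC)O[Si](CC)(CC)CC
F3 | step 17 | C3 primary iodide | COC(=O)[C@H](CO[Si](CC)(CC)CC)[C@@H]1CC=C(C)[C@H]1[C@H](O[Si](C)(C)C(C)(C)C)[C@@H](CI)[C@@H](C)[C@H](/C=C/C(C)(C)O[Si](CC)(CC)CC)O[Si](CC)(CC)CC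
F4 | step 17 | C2 aldehyde with C3 iodide | O=C[C@H](CO[Si](CC)(CC)CC)[C@@H]1CC=C(C)[C@H]1[C@H](O[Si](C)(C)C(C)(C)C)[C@@H](CI)[C@@H](C)[C@H](/C=C/C(C)(C)O[Si](CC)(CC)CC)O[Si](CC)(CC)CC
F5 | step 17 | bicyclo[5.3.0]dec-7-en-2-ol (C2 epimers) corresponding to 26 | OC1C[C@@H]([C@@H](C)[C@H](/C=C/C(C)(C)O[Si](CC)(CC)CC)O[Si](CC)(CC)CC)[C@@H](O[Si](C)(C)C(C)(C)C)[C@@H]2C(C)=CC[C@H]2[C@H]1CO[Si](CC)(CC)CC
F6 | step 20 | (2S)-epimer of 30 | C=C1[C@@H](O)C[C@@H]([C@@H](C)[C@H](/C=C/C(C)(C)O[Si](CC)(CC)CC)OC(C)=O)[C@@H](O[Si](C)(C)C(C)(C)C)[C@@H]2C(C)=CC[C@@H]12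
F7 | step 20 | (2R)-chloroacetate of 30 | C=C1[C@H](OC(=O)CCl)C[C@@H]([C@@H](C)[C@H](/C=C/C(C)(C)O[Si](CC)(CC)CC)OC(C)=O)[C@@H](O[Si](C)(C)C(C)(C)C)[C@@H]2C(C)=CC[C@@H]12
F8 | step 11 | racemic methyl 3-(triethylsilyloxy)-2-[3-(trimethylsilyloxy)cyclopent-2-en-1-yl]propanoate | COC(=O)C(CO[Si](CC)(CC)CC)C1CCC(O[Si](C)(C)C)=C1
F9 | step 11 | racemic potassium enolate | COC(=O)C(CO[Si](CC)(CC)CC)C1CCC([O-])=C1.[K+]
F10 | step 11 | racemic chlorozinc enolate | COC(=O)C(CO[Si](CC)(CC)CC)C1CCC(O[Zn]Cl)=C1
F11 | step 11 | (10S)-series aldol diastereomer of 20 (ring centres C1, C5, C6, C10 mirrored; 11R,12S) | COC(=O)[C@@H](CO[Si](CC)(CC)CC)[C@H]1CCC(=O)[C@@H]1[C@@H](O)C(=C)[C@@H](C)[C@H](/C=C/C(C)(C)O[Si](CC)(CC)CC)O[Si](CC)(CC)CC
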